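**Retrosynthetic overview**
- Feature: on the single benzene ring, C2 (OMe), C1 (CO2H) and C6 (CH2–CH(OAc)–C11H23) are contiguous. This is the pattern left when a carbon nucleophile and then CO2 add across the C6≡C1 bond of a 3-methoxybenzyne.
- Target ⇐ open-chain hydroxy acid: the acid is masked as a benzyl ester, the alcohol acetylated, the silyl ether cleaved and the ester hydrogenolysed.
- Hydroxy acid ⇐ cut C6–CH2 and C1–CO2H: 3-methoxy-5-(triisopropylsilyloxy)benzyne (from the fluoroarene by lithiation and LiF loss) + C,O-dilithiated (R)-1-chlorotridecan-2-ol + CO2.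
- Chlorohydrin ⇐ decylmagnesium bromide + (R)-epichlorohydrin, the source of the only stereocenter; fluoroarene ⇐ 3-fluoro-5-methoxyphenol.
- Ring order: no ring is formed at any stage; the benzene ring is bought.

Key step: step 3

Assumption: the β-lithiooxy alkyllithium is taken to persist between −78 and −45 °C long enough to capture the aryne; the temperature programme of the key step is built on this.

**Step 1**
Reactants: 1 3-fluoro-5-methoxyphenol
Product: 2 (3-fluoro-5-methoxyphenoxy)triisopropylsilane
Conditions: TIPSCl, imidazole, DMF, 0 °C to rt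
Reagents that add atoms: triisopropylsilyl chloride, CC(C)[Si](Cl)(C(C)C)C(C)C
Why: Imidazole-promoted O-silylation of a phenol is reliable, and the triisopropylsilyl ether is chosen because it withstands alkyllithiums at low temperature and shields both ring positions next to it.

**Step 2**
Reactants: 3 1-bromodecane; 4 (R)-epichlorohydrin
Product: 6 (R)-1-chlorotridecan-2-ol, via decylmagnesium bromide 5 (not isolated)
Conditions: Mg, THF, rt to 40 °C; then CuI (10 mol%), 4, THF, −40 to −20 °C; cold 1 M HCl
Reagents that add atoms: none
Why: Copper-catalysed Grignard opening of a terminal epoxide is an SN2 attack at the unsubstituted CH2 carbon, so no bond at the stereocenter of 4 is touched and its configuration is carried into 6 (descriptor R in both), while the low temperature keeps the chloroalkoxide from closing to a new epoxide.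

**Step 3**
Reactants: 2 (3-fluoro-5-methoxyphenoxy)triisopropylsilane; 6 (R)-1-chlorotridecan-2-ol; 7 carbon dioxide
Product: 12 2-[(2R)-2-hydroxytridecyl]-6-methoxy-4-(triisopropylsilyloxy)benzoic acid, via dilithio alkoxide 8 (not isolated), via aryllithium 9 (not isolated), via aryne 10 (not isolated), via lithio adduct 11 (not isolated)
Conditions: flask A: 6 (1.3 equiv), n-BuLi (1.3 equiv), THF, −78 °C, then LiC10H8 (lithium naphthalenide, 2.6 equiv), −78 °C; flask B: 2 (1.0 equiv), s-BuLi (1.0 equiv), THF, −78 °C; B into A by cold cannula at −78 °C, then −50 to −45 °C; 7 (gas), −78 °C; cold 1 M HCl to pH 4–5, 0 °C, crude acid used at once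
Reagents that add atoms: none
Why: Proposed new method: s-BuLi removes the ring proton of 2 flanked by F and OMe to give 9, which on warming expels LiF to aryne 10; the primary C–Li bond of 8 then adds to the aryne carbon remote from OMe, so the aryl–lithium bond of 11 lies next to the methoxy oxygen, and CO2 carboxylates that carbon. The closest known reaction type is the addition of simple alkyllithiums to 3-alkoxybenzynes made from 3-haloanisoles, with CO2 capture of the 2-alkoxyaryllithium to give 6-alkyl-2-methoxybenzoic acids; the extension is a nucleophile carrying a β-lithiooxy group, a reagent class that is made from chlorohydrins at −78 °C and is slow to eliminate because Li2O is a poor leaving group. No ring is closed: the step forms the C6–CH2 and C1–CO2H bonds of an open-chain product. No stereocenter is created; the carbinol carbon comes from 6 and no bond to it is made or broken, so its spatial arrangement is retained (the descriptor of 8 reads S only because CH2Li ranks below the undecyl chain). The step needs three selectivities: site-selective lithiation (secured by the joint acidifying effect of F and OMe and by the silyl ether shielding its two neighbours), regioselective aryne addition (secured by the inductive pull of OMe, which places the developing carbanion ortho to it), and survival of 8 against β-elimination (secured by pre-forming 9 at −78 °C and releasing the aryne only in the presence of excess 8 near −50 °C).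

**Step 4**
Reactants: 12 2-[(2R)-2-hydroxytridecyl]-6-methoxy-4-(triisopropylsilyloxy)benzoic acid
Product: 13 benzyl 2-[(2R)-2-hydroxytridecyl]-6-methoxy-4-(triisopropylsilyloxy)benzoate
Conditions: BnBr, KHCO3, DMF, 0 °C to rt
Reagents that add atoms: benzyl bromide, BrCc1ccccc1
Why: SN2 O-alkylation of the carboxylate by benzyl bromide under weakly basic conditions esterifies without activating the carboxyl carbon, so the neighbouring secondary alcohol is given no acylating partner for lactonisation and stays free.

**Step 5**
Reactants: 13 benzyl 2-[(2R)-2-hydroxytridecyl]-6-methoxy-4-(triisopropylsilyloxy)benzoate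
Product: 14 benzyl 2-[(2R)-2-acetoxytridecyl]-6-methoxy-4-(triisopropylsilyloxy)benzoate
Conditions: Ac2O, pyridine, DMAP (cat.), CH2Cl2, 0 °C to rt
Reagents that add atoms: acetic anhydride, CC(=O)OC(C)=O
Why: DMAP-catalysed acyl transfer to the secondary alcohol is fast at 0 °C and should outpace lactonisation onto the hindered 2,6-disubstituted benzyl ester, and it acylates oxygen without touching the C–O bond of the stereocenter.

**Step 6**
Reactants: 14 benzyl 2-[(2R)-2-acetoxytridecyl]-6-methoxy-4-(triisopropylsilyloxy)benzoate
Product: 15 benzyl 2-[(2R)-2-acetoxytridecyl]-4-hydroxy-6-methoxybenzoate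
Conditions: TBAF (1.1 equiv), AcOH (1.2 equiv), THF, 0 °C
Reagents that add atoms: none
Why: Fluoride-mediated desilylation cleaves the aryl O–Si bond selectively, and the acetic acid buffer protonates the phenoxide as it forms so that neither the acetate nor the benzyl ester is attacked.

**Step 7**
Reactants: 15 benzyl 2-[(2R)-2-acetoxytridecyl]-4-hydroxy-6-methoxybenzoate
Product: 16 2-[(2R)-2-acetoxytridecyl]-4-hydroxy-6-methoxybenzoic acid
Conditions: H2 (1 atm), 10% Pd/C, EtOAc, rt
Reagents that add atoms: none
Why: Palladium-catalysed hydrogenolysis of the benzylic C–O bond frees the acid under neutral conditions that leave the homobenzylic acetate, the methyl ether and the stereocenter untouched.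

**Compound list**
1 | 3-fluoro-5-methoxyphenol | COc1cc(O)cc(F)c1 | starting material
2 | (3-fluoro-5-methoxyphenoxy)triisopropylsilane | COc1cc(F)cc(O[Si](C(C)C)(C(C)C)C(C)C)c1 | intermediate
3 | 1-bromodecane | CCCCCCCCCCBr | starting material
4 | (R)-epichlorohydrin | ClC[C@H]1CO1 | starting material
5 | decylmagnesium bromide | CCCCCCCCCC[Mg]Br | intermediate
6 | (R)-1-chlorotridecan-2-ol | CCCCCCCCCCC[C@H](CCl)O | intermediate
7 | carbon dioxide | O=C=O | starting material
8 | C,O-dilithio derivative of 6, formally (2S)-1-lithio-2-(lithiooxy)tridecane (same spatial arrangement as 6) | CCCCCCCCCCC[C@H](C[Li])O[Li] | intermediate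
9 | 2-fluoro-6-methoxy-4-(triisopropylsilyloxy)phenyllithium | COc1cc(O[Si](C(C)C)(C(C)C)C(C)C)cc(F)c1[Li] | intermediate
10 | 3-methoxy-5-(triisopropylsilyloxy)benzyne | COC1=CC(O[Si](C(C)C)(C(C)C)C(C)C)=CC#C1 | intermediate
11 | lithium (2R)-1-[2-lithio-3-methoxy-5-(triisopropylsilyloxy)phenyl]tridecan-2-olate | CCCCCCCCCCC[C@H](Cc1cc(O[Si](C(C)C)(C(C)C)C(C)C)cc(OC)c1[Li])O[Li] | intermediate
12 | 2-[(2R)-2-hydroxytridecyl]-6-methoxy-4-(triisopropylsilyloxy)benzoic acid | CCCCCCCCCCC[C@H](Cc1cc(O[Si](C(C)C)(C(C)C)C(C)C)cc(OC)c1C(=O)O)O | intermediate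
13 | benzyl 2-[(2R)-2-hydroxytridecyl]-6-methoxy-4-(triisopropylsilyloxy)benzoate | CCCCCCCCCCC[C@H](Cc1cc(O[Si](C(C)C)(C(C)C)C(C)C)cc(OC)c1C(=O)OCc1ccccc1)O | intermediate
14 | benzyl 2-[(2R)-2-acetoxytridecyl]-6-methoxy-4-(triisopropylsilyloxy)benzoate | CCCCCCCCCCC[C@H](Cc1cc(O[Si](C(C)C)(C(C)C)C(C)C)cc(OC)c1C(=O)OCc1ccccc1)OC(C)=O | intermediate
15 | benzyl 2-[(2R)-2-acetoxytridecyl]-4-hydroxy-6-methoxybenzoate | CCCCCCCCCCC[C@H](Cc1cc(O)cc(OC)c1C(=O)OCc1ccccc1)OC(C)=O | intermediate
16 | 2-[(2R)-2-acetoxytridecyl]-4-hydroxy-6-methoxybenzoic acid | CCCCCCCCCCC[C@H](Cc1cc(O)cc(OC)c1C(=O)O)OC(C)=O | target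

**Step count**
Total steps: 7. Longest linear sequence: 6 steps (step 1 or step 2, then steps 3 to 7).

**Steps most likely to fail**

1. Step 3 (Proposed new method). The alkyllithium may be lost by β-elimination of Li2O before the aryllithium has expelled LiF, or the aryne may be captured by aryllithium instead of the alkyllithium, so that carbolithiation and carboxylation do not occur. The fallback uses known chemistry, sets out from 6 and comes back at 12.
 - KOH in Et2O/H2O closes 6 to (R)-2-undecyloxirane F1 without touching the stereocenter.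
 - Commercial 3-bromo-5-methoxyphenol is silylated (TIPSCl, imidazole, DMF) to (3-bromo-5-methoxyphenoxy)triisopropylsilane F2.
 - Bromine–lithium exchange on F2 (n-BuLi, THF, −78 °C) followed by BF3·OEt2-promoted SN2 opening of F1 at its CH2 carbon should give (R)-1-[3-methoxy-5-(triisopropylsilyloxy)phenyl]tridecan-2-ol F3.
 - F3, as its lithium alkoxide, is ortho-lithiated (s-BuLi, TMEDA, THF, −78 to −40 °C) at the ring carbon between OMe and the side chain, the only methoxy-ortho site not shielded by the silyl ether. CO2 and the same pH 4–5 work-up return 12.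

2. Step 4. The free hydroxy acid may close to the six-membered lactone during acidification, handling or esterification, which removes the carboxylate before it is benzylated. The fallback sets out from 12 and comes back at 13, using the lactone as a stable relay.
 - 12 is driven fully to (3R)-8-methoxy-6-(triisopropylsilyloxy)-3-undecyl-3,4-dihydroisochromen-1-one F4 (TsOH cat., CH2Cl2, rt) and purified.
 - The lactone is opened with KOH (1.0 equiv) in THF/H2O at rt, the solution is concentrated, and the potassium carboxylate is alkylated in DMF with BnBr to give 13.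

3. Step 6. Under the fluoride medium, acetyl transfer to the liberated phenoxide or acetate loss followed by ring closure onto the benzyl ester may occur. The fallback removes the fluoride step from the acetate-bearing stage by a protecting-group swap; it sets out from 13 and comes back at 16.
 - TBAF/AcOH in THF converts 13 into benzyl 4-hydroxy-2-[(2R)-2-hydroxytridecyl]-6-methoxybenzoate F5.
 - The phenol alone is benzylated (BnBr, K2CO3, acetone, rt) to benzyl 4-(benzyloxy)-2-[(2R)-2-hydroxytridecyl]-6-methoxybenzoate F6.
 - Acetylation (Ac2O, pyridine, DMAP) gives benzyl 2-[(2R)-2-acetoxytridecyl]-4-(benzyloxy)-6-methoxybenzoate F7.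
 - A single hydrogenolysis (H2, 10% Pd/C, EtOAc) cleaves both benzyl groups to give 16.

**Further compounds**
F1 | step 3 | (R)-2-undecyloxirane | CCCCCCCCCCC[C@@H]1CO1
F2 | step 3 | (3-bromo-5-methoxyphenoxy)triisopropylsilane | COc1cc(Br)cc(O[Si](C(C)C)(C(C)C)C(C)C)c1
F3 | step 3 | (R)-1-[3-methoxy-5-(triisopropylsilyloxy)phenyl]tridecan-2-ol | CCCCCCCCCCC[C@H](Cc1cc(OC)cc(O[Si](C(C)C)(C(C)C)C(C)C)c1)O
F4 | step 4 | (3R)-8-methoxy-6-(triisopropylsilyloxy)-3-undecyl-3,4-dihydroisochromen-1-one | CCCCCCCCCCC[C@@H]1Cc2cc(O[Si](C(C)C)(C(C)C)C(C)C)cc(OC)c2C(=O)O1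
F5 | step 6 | benzyl 4-hydroxy-2-[(2R)-2-hydroxytridecyl]-6-methoxybenzoate | CCCCCCCCCCC[C@H](Cc1cc(O)cc(OC)c1C(=O)OCc1ccccc1)O
F6 | step 6 | benzyl 4-(benzyloxy)-2-[(2R)-2-hydroxytridecyl]-6-methoxybenzoate | CCCCCCCCCCC[C@H](Cc1cc(OCc2ccccc2)cc(OC)c1C(=O)OCc1ccccc1)O
F7 | step 6 | benzyl 2-[(2R)-2-acetoxytridecyl]-4-(benzyloxy)-6-methoxybenzoate | CCCCCCCCCCC[C@H](Cc1cc(OCc2ccccc2)cc(OC)c1C(=O)OCc1ccccc1)OC(C)=O
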